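**Retrosynthetic overview**

- Target 28 ← bis-silylethyl ester 27 (fluoride) ← phosphonoacetate 25, whose trienoate is completed on O6 by Horner–Wadsworth–Emmons olefination with dienal 26 only after C8 is set ← enone 20 (hydride, then H2, both from the α face, give 6β-O and 8β-C12).
- Enone 20 ← 6α-silyloxy decalin 16 by desilylation, oxidation at C6 and dehydrogenation to C7=C8; C6 steers the cyclisation and is then erased and reset.
- 16 ← triene maleate 15. The feature used is that C4, C5, C10 and C9 lie in a row, so one acyclic triene whose C8=C9 maleate already carries C12 and C11 and whose C6 carries oxygen folds into both rings: C4–C5 closes ring A first, C9–C10 closes ring B second.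
- 15 ← (S)-homopropargylic silyl ether 13 (oxidative dicarbonylation of the alkyne) ← (E)-enal 9 (asymmetric propargylation) ← ethyl but-2-ynoate 3 and 5-chloropentan-2-one 1 (carbocupration fixes the E alkene).

Key step: step 8

**Remarks on the chemistry (assumptions)**

- Drimane numbering is used (ring A = C1–C5 and C10; ring B = C5–C10; C11 on C9, C12 on C8); β is the face of the C10 methyl.
- The tether between C10 and C4 needs three methylene groups (C1–C3), so the chain is built from a 4-methylpent-4-enyl unit.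
- C8 of 16 is drawn as the all-equatorial 8α epimer; either C8 epimer can be carried on, because C8 becomes trigonal in step 11.
- The sense of induction of (S)-TRIP is taken from aryl and alkenyl aldehydes; should it be reversed for this enal, the (R)-catalyst is used.
- In the hydroxy diester with 6β-OH and 8β-ester both axial, lactonisation onto C12 is expected to be easy. The ketone is therefore reduced and O6 acylated while C8 is still trigonal, and the triene is attached after the hydrogenation.

**Route**

Step 1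
Reactants: 1 5-chloropentan-2-one
Product: 2 5-chloro-2-methylpent-1-ene
Conditions: Ph3PCH3Br, KOtBu, THF, 0 °C to rt
Reagents that add atoms: methyltriphenylphosphonium bromide, C[P+](c1ccccc1)(c1ccccc1)c1ccccc1.[Br-]
Why: Wittig methylenation of the methyl ketone with the preformed non-stabilised ylide is fast at 0 °C, so olefination should outrun base-induced cyclisation of the γ-chloro ketone.

Step 2
Reactants: 2 5-chloro-2-methylpent-1-ene; 3 ethyl but-2-ynoate
Product: 7 ethyl (2E)-3,7-dimethylocta-2,7-dienoate, via 4-methylpent-4-enylmagnesium chloride 4 (not isolated), via 4-methylpent-4-enylcopper 5 (not isolated), via ethyl (2Z)-2-cuprio-3,7-dimethylocta-2,7-dienoate 6 (not isolated)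
Conditions: Mg, THF, reflux; CuBr·SMe2, THF, −40 °C; then 3, −78 °C; MeOH then aq. NH4Cl, −78 °C to rt
Reagents that add atoms: magnesium, [Mg], and CuBr·SMe2, [Cu+].[Br-].CSC (in intermediates 4 to 6 only)
Why: Syn carbocupration of the ynoate by the alkylcopper reagent at −78 °C and protonation of the alkenylcopper with retention place the new chain cis to H, which gives the (E)-trisubstituted enoate that becomes C5=C10.

Step 3
Reactants: 7 ethyl (2E)-3,7-dimethylocta-2,7-dienoate
Product: 8 (2E)-3,7-dimethylocta-2,7-dien-1-ol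
Conditions: iBu2AlH (DIBAL-H), CH2Cl2, −78 to 0 °C; aq. potassium sodium tartrate (KNaC4H4O6)
Reagents that add atoms: none
Why: DIBAL-H reduces the conjugated ester by 1,2-addition to the allylic alcohol and leaves both alkenes untouched.

Step 4
Reactants: 8 (2E)-3,7-dimethylocta-2,7-dien-1-ol
Product: 9 (2E)-3,7-dimethylocta-2,7-dienal
Conditions: MnO2, CH2Cl2, rt
Reagents that add atoms: none
Why: MnO2 oxidises the allylic alcohol selectively to the enal without isomerising the trisubstituted alkene.

Step 5
Reactants: 9 (2E)-3,7-dimethylocta-2,7-dienal; 10 allenylboronic acid pinacol ester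
Product: 12 (4S,5E)-6,10-dimethylundeca-5,10-dien-1-yn-4-ol, via O-pinacolboryl ether 11 (not isolated)
Conditions: (S)-TRIP [(S)-3,3'-bis(2,4,6-triisopropylphenyl)-1,1'-binaphthyl-2,2'-diyl hydrogen phosphate] (10 mol %), 4 Å molecular sieves, toluene, 0 °C; aq. NaHCO3
Reagents that add atoms: none
Why: Chiral phosphoric acid-catalysed propargylation with the allenylboronate passes through a six-membered chair transition state with SE2' transfer, and the (S)-catalyst is expected to direct attack to the Si face of the aldehyde and so set C6 as (S).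

Step 6
Reactants: 12 (4S,5E)-6,10-dimethylundeca-5,10-dien-1-yn-4-ol
Product: 13 tert-butyl{[(4S,5E)-6,10-dimethylundeca-5,10-dien-1-yn-4-yl]oxy}dimethylsilane
Conditions: TBSCl, imidazole, DMF, rt
Reagents that add atoms: tert-butyldimethylsilyl chloride, CC(C)(C)[Si](C)(C)Cl
Why: Imidazole-promoted silylation of a secondary allylic alcohol is routine and leaves the C6 configuration untouched.

Step 7
Reactants: 13 tert-butyl{[(4S,5E)-6,10-dimethylundeca-5,10-dien-1-yn-4-yl]oxy}dimethylsilane; 14 2-(trimethylsilyl)ethanol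
Product: 15 bis[2-(trimethylsilyl)ethyl] (2Z)-2-[(2S,3E)-2-(tert-butyldimethylsilyloxy)-4,8-dimethylnona-3,8-dienyl]but-2-enedioate
Conditions: PdI2 (2 mol %), KI (20 mol %), CO/air (4:1, 20 atm), 14 (10 equiv), 1,2-dimethoxyethane, 40 °C
Reagents that add atoms: carbon monoxide, [C-]#[O+]
Why: PdI2/KI-catalysed oxidative dialkoxycarbonylation of a terminal alkyne adds both ester groups syn across the triple bond at divalent palladium, which should give the (Z)-diester (maleate) with C12 on C8 and C11 on C9, while air reoxidises the zerovalent palladium and the silyl ether and unactivated alkenes are not substrates.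

Step 8
Reactants: 15 bis[2-(trimethylsilyl)ethyl] (2Z)-2-[(2S,3E)-2-(tert-butyldimethylsilyloxy)-4,8-dimethylnona-3,8-dienyl]but-2-enedioate
Product: 16 bis[2-(trimethylsilyl)ethyl] 6α-(tert-butyldimethylsilyloxy)drimane-11,12-dioate (8α,9β-diester, trans-decalin)
Conditions: Fe(acac)3 (0.5 equiv), PhSiH3 (2.5 equiv), EtOH/ethylene glycol (5:1, 0.01 M), argon, 60 °C
Reagents that add atoms: none
Why: An iron hydride generated from Fe(acac)3 and PhSiH3 delivers a hydrogen atom to the CH2 terminus of the isopropenyl group, the tertiary C4 radical adds to C5 (ring A, 6-endo-trig, C4–C5), the tertiary C10 radical adds to C9 of the maleate (ring B, 6-endo-trig, C9–C10), and the C8 radical next to the C12 ester is reduced to an iron enolate and protonated by ethanol. The closest known reaction type is the metal-hydride hydrogen-atom-transfer radical polyene cyclisation terminated by an electron-poor alkene. Each closure is 6-endo because the 5-exo alternative would join a tertiary radical to a fully substituted alkene carbon (C10, then C8), and the second addition is polarity-matched. C5 is controlled by C6: allylic 1,3-strain with the C10 methyl keeps H6 in the alkene plane and C4 should add anti to the larger C7 branch with the silyloxy group outside, which leaves that group equatorial (6α) after ring B closes; C10 follows from chair-on-chair closure (axial methyl, trans fusion) and C9 from the maleate geometry (C11 trans to C7, hence equatorial 9β). C8 comes from enolate protonation and is not relied on, the 8α epimer being drawn and the 8β epimer converging at enone 20. The step needs hydrogen-atom transfer at the 1,1-disubstituted alkene only, secured by its being the one unhindered electron-rich alkene, and high facial selectivity at C5, which rests on the single silyloxy stereocentre and is the main uncertainty.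

Step 9
Reactants: 16 bis[2-(trimethylsilyl)ethyl] 6α-(tert-butyldimethylsilyloxy)drimane-11,12-dioate
Product: 17 bis[2-(trimethylsilyl)ethyl] 6α-hydroxydrimane-11,12-dioate
Conditions: HF·pyridine, pyridine, THF, 0 °C to rt
Reagents that add atoms: none
Why: HF·pyridine cleaves the secondary silyl ether by attack at silicon, whereas the 2-(trimethylsilyl)ethyl esters need free fluoride ion and should survive.

Step 10
Reactants: 17 bis[2-(trimethylsilyl)ethyl] 6α-hydroxydrimane-11,12-dioate
Product: 18 bis[2-(trimethylsilyl)ethyl] 6-oxodrimane-11,12-dioate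
Conditions: Dess–Martin periodinane, NaHCO3, CH2Cl2, rt
Reagents that add atoms: none
Why: Dess–Martin oxidation converts the hindered equatorial alcohol to the C6 ketone under buffered neutral conditions, which removes the C6 stereocentre once it has controlled the cyclisation.

Step 11
Reactants: 18 bis[2-(trimethylsilyl)ethyl] 6-oxodrimane-11,12-dioate
Product: 20 bis[2-(trimethylsilyl)ethyl] 6-oxodrim-7-ene-11,12-dioate, via 6-trimethylsilyloxy drim-6-ene diester 19 (not isolated)
Conditions: LiN(SiMe3)2, Me3SiCl, THF, −78 °C; then Pd(OAc)2, MeCN, rt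
Reagents that add atoms: chlorotrimethylsilane, C[Si](C)(C)Cl (in intermediate 19 only)
Why: In this Saegusa–Ito oxidation the amide base removes the accessible C7 proton (C5–H lies between two quaternary carbons), and Pd(OAc)2 dehydrogenates the silyl enol ether to the C7=C8 enone, which makes C8 trigonal and merges both C8 epimers.

Step 12
Reactants: 20 bis[2-(trimethylsilyl)ethyl] 6-oxodrim-7-ene-11,12-dioate
Product: 21 bis[2-(trimethylsilyl)ethyl] 6β-hydroxydrim-7-ene-11,12-dioate
Conditions: NaBH4, CeCl3·7H2O, MeOH, −78 to −40 °C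
Reagents that add atoms: none
Why: Luche reduction gives 1,2-reduction of the enone with hydride delivered to the α face, the β face being screened by the axial methyl groups on C4 and C10, which sets the axial 6β-alcohol, and with C8 trigonal the hydroxyl cannot lactonise onto C12.

Step 13
Reactants: 21 bis[2-(trimethylsilyl)ethyl] 6β-hydroxydrim-7-ene-11,12-dioate; 22 (diethoxyphosphoryl)acetic acid
Product: 24 bis[2-(trimethylsilyl)ethyl] 6β-[(diethoxyphosphoryl)acetoxy]drim-7-ene-11,12-dioate, via O-acylisourea 23 (not isolated)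
Conditions: DCC, DMAP (cat.), CH2Cl2, 0 °C to rt
Reagents that add atoms: N,N'-dicyclohexylcarbodiimide, C(=NC1CCCCC1)=NC1CCCCC1 (in intermediate 23 only)
Why: Steglich esterification with the small phosphonoacetic acid should acylate the hindered axial alcohol on oxygen with retention at C6 and installs the handle for chain extension before C8 becomes tetrahedral.

Step 14
Reactants: 24 bis[2-(trimethylsilyl)ethyl] 6β-[(diethoxyphosphoryl)acetoxy]drim-7-ene-11,12-dioate
Product: 25 bis[2-(trimethylsilyl)ethyl] 6β-[(diethoxyphosphoryl)acetoxy]drimane-11,12-dioate (8β,9β-diester)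
Conditions: H2 (1–3 atm), 5% Rh on Al2O3, EtOAc, rt
Reagents that add atoms: none
Why: Heterogeneous hydrogenation of the trisubstituted enoate should occur from the α face, the β face being blocked by the C10 methyl and the pseudoaxial C6 acyloxy group, so H adds to C8α and the C12 ester ends 8β, cis to the C11 ester, and Rh on Al2O3 is chosen to limit allylic C–O hydrogenolysis.

Step 15
Reactants: 25 bis[2-(trimethylsilyl)ethyl] 6β-[(diethoxyphosphoryl)acetoxy]drimane-11,12-dioate; 26 (2E,4E)-hexa-2,4-dienal
Product: 27 bis[2-(trimethylsilyl)ethyl] 6β-[(2E,4E,6E)-octa-2,4,6-trienoyloxy]drimane-11,12-dioate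
Conditions: LiCl, DBU, MeCN, 0 °C to rt
Reagents that add atoms: none
Why: Horner–Wadsworth–Emmons olefination under LiCl/amine conditions couples the stabilised phosphonate with the dienal to give the new C2'=C3' alkene with (E) geometry, and the base is too weak to enolise the C8 or C9 esters.

Step 16
Reactants: 27 bis[2-(trimethylsilyl)ethyl] 6β-[(2E,4E,6E)-octa-2,4,6-trienoyloxy]drimane-11,12-dioate
Product: 28 6β-[(2E,4E,6E)-octa-2,4,6-trienoyloxy]drimane-11,12-dioic acid (CNP0462207.1)
Conditions: Bu4NF, THF, 0 °C to rt; then aq. HCl to pH 3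
Reagents that add atoms: none
Why: Fluoride attacks silicon and fragments each 2-(trimethylsilyl)ethyl ester into carboxylate, ethylene and Me3SiF, conditions under which the hindered trienoate ester and the C8 stereocentre are expected to survive.

**Compound list**

1 | 5-chloropentan-2-one | CC(=O)CCCCl | starting material
2 | 5-chloro-2-methylpent-1-ene | C=C(C)CCCCl | intermediate
3 | ethyl but-2-ynoate | CC#CC(=O)OCC | starting material
4 | 4-methylpent-4-enylmagnesium chloride | C=C(C)CCC[Mg]Cl | intermediate (not isolated)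
5 | 4-methylpent-4-enylcopper | C=C(C)CCC[Cu] | intermediate (not isolated)
6 | ethyl (2Z)-2-cuprio-3,7-dimethylocta-2,7-dienoate | C=C(C)CCC/C(C)=C(\[Cu])C(=O)OCC | intermediate (not isolated)
7 | ethyl (2E)-3,7-dimethylocta-2,7-dienoate | C=C(C)CCC/C(C)=C/C(=O)OCC | intermediate
8 | (2E)-3,7-dimethylocta-2,7-dien-1-ol | C=C(C)CCC/C(C)=C/CO | intermediate
9 | (2E)-3,7-dimethylocta-2,7-dienal | C=C(C)CCC/C(C)=C/C=O | intermediate
10 | allenylboronic acid pinacol ester (4,4,5,5-tetramethyl-2-propa-1,2-dienyl-1,3,2-dioxaborolane) | C=C=CB1OC(C)(C)C(C)(C)O1 | starting material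
11 | 2-{[(4S,5E)-6,10-dimethylundeca-5,10-dien-1-yn-4-yl]oxy}-4,4,5,5-tetramethyl-1,3,2-dioxaborolane | C=C(C)CCC/C(C)=C/[C@@H](OB1OC(C)(C)C(C)(C)O1)CC#C | intermediate (not isolated)
12 | (4S,5E)-6,10-dimethylundeca-5,10-dien-1-yn-4-ol | C=C(C)CCC/C(C)=C/[C@@H](O)CC#C | intermediate
13 | tert-butyl{[(4S,5E)-6,10-dimethylundeca-5,10-dien-1-yn-4-yl]oxy}dimethylsilane | C=C(C)CCC/C(C)=C/[C@@H](O[Si](C)(C)C(C)(C)C)CC#C | intermediate
14 | 2-(trimethylsilyl)ethanol | C[Si](C)(C)CCO | starting material
15 | bis[2-(trimethylsilyl)ethyl] (2Z)-2-[(2S,3E)-2-(tert-butyldimethylsilyloxy)-4,8-dimethylnona-3,8-dienyl]but-2-enedioate | C=C(C)CCC/C(C)=C/[C@@H](O[Si](C)(C)C(C)(C)C)C/C(C(=O)OCC[Si](C)(C)C)=C/C(=O)OCC[Si](C)(C)C | intermediate (key-step precursor)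
16 | bis[2-(trimethylsilyl)ethyl] 6α-(tert-butyldimethylsilyloxy)drimane-11,12-dioate; trans-decalin with 5α-H, 10β-CH3, C11 ester 9β, C12 ester 8α, silyloxy equatorial | CC(C)(C)[Si](C)(C)O[C@H]1C[C@@H](C(=O)OCC[Si](C)(C)C)[C@H](C(=O)OCC[Si](C)(C)C)[C@@]2(C)CCCC(C)(C)[C@H]12 | intermediate (key-step product)
17 | bis[2-(trimethylsilyl)ethyl] 6α-hydroxydrimane-11,12-dioate; 5α-H, 8α and 9β esters, 10β-CH3 | O[C@H]1C[C@@H](C(=O)OCC[Si](C)(C)C)[C@H](C(=O)OCC[Si](C)(C)C)[C@@]2(C)CCCC(C)(C)[C@H]12 | intermediate
18 | bis[2-(trimethylsilyl)ethyl] 6-oxodrimane-11,12-dioate; 5α-H, 8α and 9β esters, 10β-CH3 | O=C1C[C@@H](C(=O)OCC[Si](C)(C)C)[C@H](C(=O)OCC[Si](C)(C)C)[C@@]2(C)CCCC(C)(C)[C@H]12 | intermediate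
19 | bis[2-(trimethylsilyl)ethyl] 6-(trimethylsilyloxy)drim-6-ene-11,12-dioate; 5α-H, 8α and 9β esters, 10β-CH3 | C[Si](C)(C)OC1=C[C@@H](C(=O)OCC[Si](C)(C)C)[C@H](C(=O)OCC[Si](C)(C)C)[C@@]2(C)CCCC(C)(C)[C@H]12 | intermediate (not isolated)
20 | bis[2-(trimethylsilyl)ethyl] 6-oxodrim-7-ene-11,12-dioate; 5α-H, 9β ester, 10β-CH3 | O=C1C=C(C(=O)OCC[Si](C)(C)C)[C@H](C(=O)OCC[Si](C)(C)C)[C@@]2(C)CCCC(C)(C)[C@H]12 | intermediate
21 | bis[2-(trimethylsilyl)ethyl] 6β-hydroxydrim-7-ene-11,12-dioate; 5α-H, 9β ester, 10β-CH3, axial hydroxyl | O[C@@H]1C=C(C(=O)OCC[Si](C)(C)C)[C@H](C(=O)OCC[Si](C)(C)C)[C@@]2(C)CCCC(C)(C)[C@H]12 | intermediate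
22 | (diethoxyphosphoryl)acetic acid | CCOP(=O)(OCC)CC(=O)O | starting material
23 | O-[(diethoxyphosphoryl)acetyl]-N,N'-dicyclohexylisourea | CCOP(=O)(OCC)CC(=O)OC(=NC1CCCCC1)NC1CCCCC1 | intermediate (not isolated)
24 | bis[2-(trimethylsilyl)ethyl] 6β-[(diethoxyphosphoryl)acetoxy]drim-7-ene-11,12-dioate; 5α-H, 9β ester, 10β-CH3 | CCOP(=O)(OCC)CC(=O)O[C@@H]1C=C(C(=O)OCC[Si](C)(C)C)[C@H](C(=O)OCC[Si](C)(C)C)[C@@]2(C)CCCC(C)(C)[C@H]12 | intermediate
25 | bis[2-(trimethylsilyl)ethyl] 6β-[(diethoxyphosphoryl)acetoxy]drimane-11,12-dioate; 5α-H, 8β and 9β esters (cis), 10β-CH3 | CCOP(=O)(OCC)CC(=O)O[C@@H]1C[C@H](C(=O)OCC[Si](C)(C)C)[C@H](C(=O)OCC[Si](C)(C)C)[C@@]2(C)CCCC(C)(C)[C@H]12 | intermediate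
26 | (2E,4E)-hexa-2,4-dienal | C/C=C/C=C/C=O | starting material
27 | bis[2-(trimethylsilyl)ethyl] 6β-[(2E,4E,6E)-octa-2,4,6-trienoyloxy]drimane-11,12-dioate; 5α-H, 8β and 9β esters, 10β-CH3 | C/C=C/C=C/C=C/C(=O)O[C@@H]1C[C@H](C(=O)OCC[Si](C)(C)C)[C@H](C(=O)OCC[Si](C)(C)C)[C@@]2(C)CCCC(C)(C)[C@H]12 | intermediate
28 | 6β-[(2E,4E,6E)-octa-2,4,6-trienoyloxy]drimane-11,12-dioic acid; 5α-H, 8β- and 9β-CO2H, 10β-CH3 (CNP0462207.1) | C/C=C/C=C/C=C/C(=O)O[C@@H]1C[C@H](C(=O)O)[C@H](C(=O)O)[C@@]2(C)CCCC(C)(C)[C@H]12 | target

**Step count**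

Total: 16 steps. Longest linear sequence: 16 steps (1 to 28).

**Steps most likely to fail, with fallbacks**

Step 8 (key bicyclisation). Several processes may fail here.
- Facial selectivity at C5 relative to C6 may be poor. Because C6 is later oxidised, this would show up as loss of enantiomeric purity at ketone 18.
- The C4 radical may be reduced before it reaches the branched, hindered C5.
- If the opposite alkene face were clearly preferred, the (R)-alcohol made with (R)-TRIP would be tried first.
- The fallback changes the approach to a chiral-pool entry that needs no cyclisation. It sets out from 2-(trimethylsilyl)ethanol 14 and commercial (−)-polygodial (C1C=C(C=O)[C@H](C=O)[C@@]2(C)CCCC(C)(C)[C@H]12) and comes back to the route at enone 20.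
- Pinnick oxidation of both aldehydes (NaClO2, NaH2PO4, 2-methylbut-2-ene, tBuOH/H2O) should give drim-7-ene-11,12-dioic acid F1 without epimerising C9.
- Mitsunobu esterification of F1 with 14 (PPh3, diisopropyl azodicarboxylate, THF, 0 °C) should give bis[2-(trimethylsilyl)ethyl] drim-7-ene-11,12-dioate F2.
- Allylic oxidation of F2 at C6 (tBuOOH, catalytic Rh2(cap)4, dirhodium tetrakis(caprolactamate), CH2Cl2) should give 20. Steps 12 to 16 then follow unchanged.

Step 7 (oxidative dicarbonylation with 2-(trimethylsilyl)ethanol). What may go wrong is slow or incomplete alkoxycarbonylation, because the silyl alcohol is a co-reagent and not the solvent; partial Z to E isomerisation or furanone formation could accompany it.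
- The fallback fixes the cis geometry in a ring first. It sets out from alkyne 13 and comes back at 15.
- Carbonylation in aqueous dioxane (PdI2, KI, CO/air, dioxane/H2O) should give 3-[(2S,3E)-2-(tert-butyldimethylsilyloxy)-4,8-dimethylnona-3,8-dienyl]furan-2,5-dione F3.
- Opening of F3 with 14 (catalytic DMAP, CH2Cl2) should give the mono[2-(trimethylsilyl)ethyl] (Z)-hydrogen butenedioate F4. It is drawn as the C11 ester; the regiochemistry is without consequence.
- Mitsunobu esterification of the remaining acid with 14 (PPh3, diisopropyl azodicarboxylate, 0 °C) should give 15.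

Step 14 (hydrogenation of the allylic ester). What may go wrong is hydrogenolysis of the pseudoaxial allylic C6–O bond, or slow reduction of the hindered enoate.
- The fallback changes the order of events. It sets out from enone 20 and comes back at 25.
- Hydrogenation at the ene-dione stage, where no allylic leaving group is present (H2, Pd on carbon, EtOAc), should give bis[2-(trimethylsilyl)ethyl] 6-oxodrimane-11,12-dioate with 8β,9β esters F5.
- Reduction at low temperature (NaBH4, CeCl3·7H2O, MeOH, −78 °C) should give bis[2-(trimethylsilyl)ethyl] 6β-hydroxydrimane-11,12-dioate with 8β,9β esters F6.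
- F6 is acylated at once with 22 (DCC, DMAP, CH2Cl2) to give 25.
- The drawback is that the hydroxyl and the C12 ester of F6 are both axial, so lactonisation can compete. For that reason this order is the reserve and not the first choice.

Further compounds
F1 | step 8 | drim-7-ene-11,12-dioic acid; 5α-H, 9β-CO2H, 10β-CH3 | C1C=C(C(=O)O)[C@H](C(=O)O)[C@@]2(C)CCCC(C)(C)[C@H]12
F2 | step 8 | bis[2-(trimethylsilyl)ethyl] drim-7-ene-11,12-dioate; 5α-H, 9β ester, 10β-CH3 | C1C=C(C(=O)OCC[Si](C)(C)C)[C@H](C(=O)OCC[Si](C)(C)C)[C@@]2(C)CCCC(C)(C)[C@H]12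
F3 | step 7 | 3-[(2S,3E)-2-(tert-butyldimethylsilyloxy)-4,8-dimethylnona-3,8-dienyl]furan-2,5-dione | C=C(C)CCC/C(C)=C/[C@@H](O[Si](C)(C)C(C)(C)C)CC1=CC(=O)OC1=O
F4 | step 7 | (2Z)-2-[(2S,3E)-2-(tert-butyldimethylsilyloxy)-4,8-dimethylnona-3,8-dienyl]-4-oxo-4-[2-(trimethylsilyl)ethoxy]but-2-enoic acid | C=C(C)CCC/C(C)=C/[C@@H](O[Si](C)(C)C(C)(C)C)C/C(C(=O)O)=C/C(=O)OCC[Si](C)(C)C
F5 | step 14 | bis[2-(trimethylsilyl)ethyl] 6-oxodrimane-11,12-dioate; 5α-H, 8β and 9β esters, 10β-CH3 | O=C1C[C@H](C(=O)OCC[Si](C)(C)C)[C@H](C(=O)OCC[Si](C)(C)C)[C@@]2(C)CCCC(C)(C)[C@H]12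
F6 | step 14 | bis[2-(trimethylsilyl)ethyl] 6β-hydroxydrimane-11,12-dioate; 5α-H, 8β and 9β esters, 10β-CH3 | O[C@@H]1C[C@H](C(=O)OCC[Si](C)(C)C)[C@H](C(=O)OCC[Si](C)(C)C)[C@@]2(C)CCCC(C)(C)[C@H]12
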